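## Structural features

The target is a cis-fused decahydroquinoline: a piperidine ring (N1, C2, C3, C4, C4a, C8a) shares the C4a–C8a bond with a cyclohexane ring (C4a, C5, C6, C7, C8, C8a). C2 (R) carries a methyl group and the adjacent C3 (S) carries the (E)-oct-2-enoyloxy group, trans to it. C5 (R) carries a 5-hydroxyoctyl chain whose carbinol carbon C5′ (R) is too far from the ring for any relay of configuration. C8a, C4a and C5 are contiguous: H2, H4a, H5 and H8a lie on one face, so the methyl group, the C8a–C8 bond and the C4a–C5 bond sit on one face of the piperidine ring and the C3 oxygen on the other, while N1, C4 and the side chain are all cis on the carbocycle. The fragile groups are the enoate (reducible, a conjugate acceptor, prone to O→N acyl shift onto the neighbouring secondary amine), the basic N–H and the free secondary alcohol. The real difficulty is the C8a/C4a/C5 triad, because C5 has no activating neighbour and cannot be corrected by epimerisation. A second difficulty is that the C3 oxygen lies on the face from which a hydride reagent would approach a C3 carbonyl. The key step exploits the fact that a C3 ketone turns C4=C4a into an enone whose β-carbon is C4a: a furan-derived 2H-pyridin-3-one supplies this array, and its C8a substituent, held axial by the N-sulfonyl group, can deliver a C5 radical to C4a on one face only.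

## Logic of the disconnections

**32 ⇒ 31 ⇒ 29 + 30.** The N–CO2t-Bu and O–Si bonds of 31 are cut first, because one protic acid removes both while the nitrogen stays protonated. Behind that, the alkyl–oxygen bond C3–O is cut (not the acyl–oxygen bond), giving 30 and 29, in which C3 has the opposite configuration to 32. The reason is that hydride should reach a C3 carbonyl only on the face away from the axial C2 methyl group, which gives the 3R carbinol. Cutting at C3–O removes the eight-carbon acyl group and the configurational correction together. The forward step must be a clean SN2 displacement at a hindered secondary carbon, with nitrogen blocked as a carbamate so that it neither attacks the activated carbinol nor is acylated.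

**29 ⇒ 27 ⇒ 26.** The N–C(carbamate) bond is exchanged for the N–S bond of 27, and the C3–H bond is then taken back to the C3 carbonyl of 26. The sulfonyl group is needed for all earlier steps but cannot be removed in the presence of the enoate, so the exchange must precede acylation. This removes one stereocentre and returns to the ketone that the key step produces. The forward reduction must be facially selective, and the electron-transfer desulfonylation must find no other reducible group.

**26 ⇒ 25.** The C4a–C5 bond is cut homolytically, which opens the carbocycle and removes the C4a and C5 stereocentres. C5 becomes a carboxyl-bearing carbon of undefined configuration and C4a the β-carbon of an enone. A bicyclic problem with three contiguous centres becomes a monocyclic one with two centres (C2, C8a) flanking nitrogen. The forward step must generate the radical without reducing the enone, close cis, and place the chain pseudo-equatorial.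

**25 ⇒ 24 ⇒ 23.** The acyl–O–N bond of the active ester and the C3 oxidation level are adjusted. The enone is base-sensitive (loss of sulfinate with aromatisation), so the carbonyl is carried as an allylic alcohol through all basic and hydridic steps and restored just before activation. Oxidation and esterification must therefore be non-basic.

**23 ⇒ 14 + 20.** The C5–C6 bond is cut next to the carboxyl group, which splits the molecule into a ring fragment and the complete side chain, with the C5′ stereocentre on the smaller piece. The carboxylic acid is alkylated as its dianion so that no ester hydrolysis is needed later. The forward step needs a primary iodide, a masked ketone and two silyl ethers of different lability.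

**14 ⇒ 13 ⇒ 11 ⇒ 10 ⇒ 9.** The C6–I bond, the C6–O bond (anti-Markovnikov hydration of a terminal alkene), the O–SiEt3 bond and the C3–H bond are removed in turn. This reduces the ring fragment to an allyl-substituted enone. The forward steps need chemoselective hydroboration of the terminal over the ring alkene and a 1,2-selective carbonyl reduction.

**9 ⇒ 7 + 8.** The C8a–C8 bond is cut to an N-sulfonyliminium ion and an allyl nucleophile. This sets C8a relative to C2 and brings in C6–C8 in one step. The forward step must be 2,6-cis selective, which the axial C2 methyl group and axial attack should ensure.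

**7 ⇒ 6 ⇒ 4 ⇒ 1 + 2.** The N1–C8a bond and the ring oxygenation are traced back to a furan, the N–S(tolyl) bond to an amine, and the C2–H/C2–N bonds to a ketone and a chiral sulfinamide. All ring carbons then come from a cheap furan, and C2 is the only stereocentre that has to be made with a reagent. The forward step needs a diastereoselective imine reduction.

**20 ⇒ 19 ⇒ 18 ⇒ 15 + 16.** The carboxyl group is traced to a terminal alkene one carbon longer, the O–Si bond is removed, and the C3′–C4′ bond is cut to a Grignard reagent and a terminal epoxide. C5′ then comes unchanged from the chiral pool. The forward step needs regioselective opening at the CH2 terminus.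

## Other disconnections considered

**Alternative 1:** The cut is C4–C4a, closing the piperidinone ring. The precursor is the cyclohexenyl ester A1, in which only C8a is fixed. Catalytic KOC(CH3)3 would form the methyl-ketone enolate, which adds through C4 to C4a (6-exo-trig Michael addition) to give the keto ester A2.
- In its favour: the step is polar, catalytic and needs no special equipment. Because the addition is reversible and C2 and C5 can enolise, three centres could settle under thermodynamic control, which is broader convergence than the chosen step offers (better). Nitrogen carries a carbamate from the start, so no sulfonamide–carbamate exchange is needed (better).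
- Against it here: A2 carries an ester at C5, not the chain. The ester carbon would have to be taken to the aldehyde level, olefinated with a seven-carbon ylide bearing the carbinol, and hydrogenated, all next to an epimerisable centre and with the C3 ketone differentiated first. Whether the equilibrium favours the all-cis isomer is not assured. A1 needs its own asymmetric allylic amination.
- Comparison: both plans give a cis-fused 3-ketone and face the same C3 problem (equal). The chosen plan brings in the whole side chain before ring closure and is more convergent. Overall step counts should be similar.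

**Alternative 2:** The cuts are N1–C8a and C8–C8a, closing both rings. Aqueous CF3CO2H would unmask the aldehyde of the acetal A3; condensation with the secondary amine gives the cyclic iminium ion, and the Z-vinylsilane attacks C8a at its silicon-bearing carbon with loss of silicon to give A4.
- In its favour: two rings and two bonds form in one operation (better). Enamine–iminium exchange can correct C4a before closure. C2 and C3 are set in an acyclic precursor, so no inversion at C3 is needed (better).
- Against it here: A3 carries four stereocentres and a geometrically pure vinylsilane on a linear chain and would take a long sequence. Ring fusion and C8a rely on a chair preference of about the same uncertainty as the chosen step (equal). Protodesilylation can compete in aqueous acid. A4 still needs hydrogenation (which also removes both benzyl groups), N-protection, acylation and deprotection, so the endgame is no shorter (equal).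
- Comparison: the alternative's key step is the more powerful, but the chosen plan reaches its precursor from cheaper chiral inputs in fewer linear steps.

**Alternative 3:** This is a skeletal reorganisation in which N1–C2 forms and the old N–C3 bond breaks. (CF3CO)2O/Et3N on heating would activate the carbinol of the octahydroindole A5; nitrogen displaces it to give an aziridinium ion, and trifluoroacetate opens this at C3 to give the ring-expanded ester A6.
- In its favour: two stereospecific inversions deliver the 2,3-trans arrangement with the correct C3–O bond directly (better than reduction plus inversion). A6 could be O-deacylated, O-acylated as a tertiary amine without N-protection and N-deallylated with Pd(PPh3)4, an endgame at least as short as the chosen one (equal or better).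
- Against it here: the whole burden of the C8a/C4a/C5 triad is moved into A5, a cis-octahydroindole with four ring centres and a carbinol centre, for which no short route is evident. The regiochemistry of aziridinium opening (two secondary carbons) depends on a thermodynamic preference that the cis-fused bicycle may alter.
- Comparison: this alternative is stronger at C2/C3 and weaker at the triad, which is the harder problem; the chosen plan solves the triad in one step from a monocycle.

Key step: step 15

Remark on the chemistry: hydride is taken to add to the C3 carbonyl of 9 and of 26 on the face away from the axial C2 methyl group (2,3-cis alcohols). A reduce-then-acylate order would therefore give the C3 epimer of the target, so acylation is done with inversion (step 18).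

Remark on the structures: 25 and 26 carry the same configuration as 32 at C2, C8a and C5′, and 26 also at C4a and C5; no descriptor had to be changed.

## Route

Step 1
Reactants: 1 2-acetylfuran [1-(furan-2-yl)ethan-1-one]; 2 (R)-2-methylpropane-2-sulfinamide
Product: 4 (R)-N-[(1R)-1-(furan-2-yl)ethyl]-2-methylpropane-2-sulfinamide, via N-sulfinyl ketimine 3 (not isolated)
Conditions: Ti(OEt)4, THF, 65 °C; then NaBH4, −48 °C
Reagents that add atoms: none
Why: Asymmetric reductive amination with a tert-butanesulfinamide auxiliary: Ti(OEt)4 drives condensation to the (E)-ketimine, and NaBH4 should deliver hydride through a cyclic, metal-bridged transition state to the face that gives the R carbon from the (R)-sulfinyl aryl methyl ketimine. This sets C2 of the target.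

Step 2
Reactants: 4 (R)-N-[(1R)-1-(furan-2-yl)ethyl]-2-methylpropane-2-sulfinamide
Product: 6 N-[(1R)-1-(furan-2-yl)ethyl]-4-methylbenzenesulfonamide, via ammonium chloride 5 (not isolated)
Conditions: HCl (4 M in dioxane), MeOH, 0 °C; evaporate; TsCl, Et3N, CH2Cl2, 0 °C → rt
Reagents that add atoms: 4-methylbenzenesulfonyl chloride (TsCl), Cc1ccc(cc1)S(=O)(=O)Cl
Why: Acidic methanolysis cleaves the N–S bond without touching the stereocentre, and the crude salt is N-sulfonylated. The sulfonyl group is needed for the oxidative ring expansion and for A(1,3) control in steps 4 and 15.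

Step 3
Reactants: 6 N-[(1R)-1-(furan-2-yl)ethyl]-4-methylbenzenesulfonamide
Product: 7 (2R)-6-hydroxy-2-methyl-1-(4-methylbenzenesulfonyl)-1,6-dihydro-2H-pyridin-3-one (both C6 epimers)
Conditions: mCPBA, CH2Cl2, 0 °C → rt
Reagents that add atoms: 3-chloroperoxybenzoic acid (mCPBA), OOC(=O)c1cccc(Cl)c1
Why: Aza-Achmatowicz oxidation: epoxidation of the furan, opening to the cis-enedione and closure of the sulfonamide nitrogen onto the aldehyde carbon. C2 is untouched and the hemiaminal configuration is irrelevant because C6 is ionised next.

Step 4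
Reactants: 7 (2R)-6-hydroxy-2-methyl-1-(4-methylbenzenesulfonyl)-1,6-dihydro-2H-pyridin-3-one; 8 allyltrimethylsilane
Product: 9 (2R,6S)-2-methyl-1-(4-methylbenzenesulfonyl)-6-(prop-2-en-1-yl)-1,6-dihydro-2H-pyridin-3-one
Conditions: BF3·OEt2, CH2Cl2, −78 °C
Reagents that add atoms: none
Why: Hosomi–Sakurai-type allylation of the N-sulfonyliminium ion formed by ionising the hemiaminal. A(1,3) strain with the sulfonyl group holds the C2 methyl group pseudo-axial, and axial attack through a chair-like transition state places the allyl group axial on the same face, giving the 2,6-cis (6S) product. This sets C8a of the target.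

Step 5
Reactants: 9 (2R,6S)-2-methyl-1-(4-methylbenzenesulfonyl)-6-(prop-2-en-1-yl)-1,6-dihydro-2H-pyridin-3-one
Product: 10 (2R,3R,6S)-2-methyl-1-(4-methylbenzenesulfonyl)-6-(prop-2-en-1-yl)-1,2,3,6-tetrahydropyridin-3-ol
Conditions: NaBH4, CeCl3·7H2O, MeOH, −40 °C
Reagents that add atoms: none
Why: Luche 1,2-reduction masks the enone carbonyl so that borane and strong base can be used. Hydride should add anti to the axial methyl group (3R), but this centre is only temporary and is re-oxidised in step 13.

Step 6
Reactants: 10 (2R,3R,6S)-2-methyl-1-(4-methylbenzenesulfonyl)-6-(prop-2-en-1-yl)-1,2,3,6-tetrahydropyridin-3-ol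
Product: 11 (2R,3R,6S)-2-methyl-1-(4-methylbenzenesulfonyl)-6-(prop-2-en-1-yl)-3-[(triethylsilyl)oxy]-1,2,3,6-tetrahydropyridine
Conditions: Et3SiCl, imidazole, CH2Cl2, 0 °C
Reagents that add atoms: chlorotriethylsilane, CC[Si](Cl)(CC)CC
Why: Standard silylation of a secondary alcohol. The triethylsilyl ether is chosen because it can later be cleaved with mild acid beside the tert-butyldimethylsilyl ether of the side chain.

Step 7
Reactants: 11 (2R,3R,6S)-2-methyl-1-(4-methylbenzenesulfonyl)-6-(prop-2-en-1-yl)-3-[(triethylsilyl)oxy]-1,2,3,6-tetrahydropyridine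
Product: 13 3-[(2S,5R,6R)-6-methyl-1-(4-methylbenzenesulfonyl)-5-[(triethylsilyl)oxy]-1,2,5,6-tetrahydropyridin-2-yl]propan-1-ol, via B-alkyl-9-borabicyclononane 12 (not isolated)
Conditions: 9-BBN, THF, 0 °C → rt; then aq. NaOH, H2O2, 0 °C
Reagents that add atoms: hydrogen peroxide, OO
Why: Anti-Markovnikov hydroboration–oxidation. The bulky borane adds to the monosubstituted alkene much faster than to the hindered cis-disubstituted ring alkene, so the ring double bond needed for the later enone is kept.

Step 8
Reactants: 13 3-[(2S,5R,6R)-6-methyl-1-(4-methylbenzenesulfonyl)-5-[(triethylsilyl)oxy]-1,2,5,6-tetrahydropyridin-2-yl]propan-1-ol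
Product: 14 (2R,3R,6S)-6-(3-iodopropyl)-2-methyl-1-(4-methylbenzenesulfonyl)-3-[(triethylsilyl)oxy]-1,2,3,6-tetrahydropyridine
Conditions: I2, PPh3, imidazole, CH2Cl2, 0 °C
Reagents that add atoms: iodine, II
Why: Appel-type conversion of a primary alcohol to the iodide under imidazole-buffered conditions that leave the silyl ether intact. The tertiary sulfonamide nitrogen is not nucleophilic enough to interfere.

Step 9
Reactants: 15 6-bromohex-1-ene; 16 (R)-2-propyloxirane [(R)-1,2-epoxypentane]
Product: 18 (4R)-undec-10-en-4-ol, via hex-5-enylmagnesium bromide 17 (not isolated)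
Conditions: Mg, THF, rt; then CuI (10 mol %), −30 → 0 °C
Reagents that add atoms: none
Why: Copper-catalysed Grignard opening of a terminal epoxide at the CH2 carbon. The stereocentre is not involved and stays R, which supplies C5′ of the target from the chiral pool.

Step 10
Reactants: 18 (4R)-undec-10-en-4-ol
Product: 19 tert-butyldimethyl{[(4R)-undec-10-en-4-yl]oxy}silane
Conditions: t-BuMe2SiCl, imidazole, DMF, rt
Reagents that add atoms: tert-butylchlorodimethylsilane, CC(C)(C)[Si](C)(C)Cl
Why: Standard silylation. The tert-butyldimethylsilyl ether survives every later step up to the final acid treatment.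

Step 11
Reactants: 19 tert-butyldimethyl{[(4R)-undec-10-en-4-yl]oxy}silane
Product: 20 (7R)-7-[(tert-butyldimethylsilyl)oxy]decanoic acid
Conditions: RuCl3·xH2O (cat.), NaIO4, EtOAc/MeCN/H2O, 0 °C → rt
Reagents that add atoms: sodium periodate, [Na+].[O-]I(=O)(=O)=O; water, O
Why: Catalytic RuO4 cleaves the terminal alkene to the carboxylic acid with loss of the terminal carbon, giving the ten-carbon acid in one operation. Secondary silyl ethers tolerate these conditions.

Step 12
Reactants: 14 (2R,3R,6S)-6-(3-iodopropyl)-2-methyl-1-(4-methylbenzenesulfonyl)-3-[(triethylsilyl)oxy]-1,2,3,6-tetrahydropyridine; 20 (7R)-7-[(tert-butyldimethylsilyl)oxy]decanoic acid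
Product: 23 (7R)-7-[(tert-butyldimethylsilyl)oxy]-2-{3-[(2S,5R,6R)-5-hydroxy-6-methyl-1-(4-methylbenzenesulfonyl)-1,2,5,6-tetrahydropyridin-2-yl]propyl}decanoic acid (both C2 epimers of the acid chain), via dilithium enediolate 21 (not isolated), via triethylsilyl-protected acid 22 (not isolated)
Conditions: LiN(iPr)2, THF, 0 °C; DMPU; add 14, −78 °C → rt; 1 M HCl to pH 3; crude, PPTS, MeOH, rt
Reagents that add atoms: none
Why: Alkylation of a carboxylic acid dianion with a primary iodide forms C5–C6 and gives the free acid directly, so no ester hydrolysis is needed near the later enone. The new centre (C5) forms unselectively, which does not matter because it is erased in step 15. Buffered methanolysis then removes the triethylsilyl ether much faster than the hindered tert-butyldimethylsilyl ether.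

Step 13
Reactants: 23 (7R)-7-[(tert-butyldimethylsilyl)oxy]-2-{3-[(2S,5R,6R)-5-hydroxy-6-methyl-1-(4-methylbenzenesulfonyl)-1,2,5,6-tetrahydropyridin-2-yl]propyl}decanoic acid
Product: 24 (7R)-7-[(tert-butyldimethylsilyl)oxy]-2-{3-[(2S,6R)-6-methyl-1-(4-methylbenzenesulfonyl)-5-oxo-1,2,5,6-tetrahydropyridin-2-yl]propyl}decanoic acid
Conditions: Dess–Martin periodinane, CH2Cl2, 0 °C → rt
Reagents that add atoms: none
Why: Dess–Martin oxidation of the allylic alcohol tolerates the free acid and the silyl ether. The medium is non-basic, so neither C2 epimerisation nor sulfinate elimination from the restored enone is expected.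

Step 14
Reactants: 24 (7R)-7-[(tert-butyldimethylsilyl)oxy]-2-{3-[(2S,6R)-6-methyl-1-(4-methylbenzenesulfonyl)-5-oxo-1,2,5,6-tetrahydropyridin-2-yl]propyl}decanoic acid
Product: 25 1,3-dioxoisoindolin-2-yl (7R)-7-[(tert-butyldimethylsilyl)oxy]-2-{3-[(2S,6R)-6-methyl-1-(4-methylbenzenesulfonyl)-5-oxo-1,2,5,6-tetrahydropyridin-2-yl]propyl}decanoate (both C2 epimers of the acid chain)
Conditions: N-hydroxyphthalimide, DIC, DMAP (cat.), CH2Cl2, 0 °C → rt
Reagents that add atoms: N-hydroxyphthalimide, ON1C(=O)c2ccccc2C1=O
Why: Steglich-type carbodiimide esterification gives the redox-active ester. The acidic N-hydroxy imide is acylated under near-neutral conditions that the enone tolerates.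

Step 15
Reactants: 25 1,3-dioxoisoindolin-2-yl (7R)-7-[(tert-butyldimethylsilyl)oxy]-2-{3-[(2S,6R)-6-methyl-1-(4-methylbenzenesulfonyl)-5-oxo-1,2,5,6-tetrahydropyridin-2-yl]propyl}decanoate
Product: 26 (2R,4aR,5R,8aS)-5-{(5R)-5-[(tert-butyldimethylsilyl)oxy]octyl}-2-methyl-1-(4-methylbenzenesulfonyl)octahydroquinolin-3(2H)-one
Conditions: undivided cell, graphite-felt cathode, Zn anode, constant current (5 mA, ca. 2.2 F/mol), n-Bu4NPF6, (CF3)2CHOH (3 equiv), DMF (0.01 M), 0 °C → rt; aq. NH4Cl
Reagents that add atoms: none
Why: At the cathode the N-(acyloxy)phthalimide, the most easily reduced group in 25, takes up one electron, its N–O bond breaks, and loss of CO2 leaves a secondary radical at C5. This nucleophilic radical adds to the electron-poor β-carbon C4a of the enone in a 6-exo-trig closure of the carbocycle, and the resulting α-keto radical at C4 is reduced to a zinc enolate that (CF3)2CHOH protonates. The closest known reaction type is the reductive decarboxylative radical conjugate (Giese) addition of N-(acyloxy)phthalimides, established under cathodic, photoredox and metal-reductant conditions and used here intramolecularly. C4a is controlled by C8a: A(1,3) strain with the N-sulfonyl group holds the C8a side chain pseudo-axial, so the tether can reach C4a only on its own face and the ring fusion must be cis. C5 is controlled by the chair-like transition state of the forming ring, in which the silyloxyoctyl chain on the planar radical carbon should prefer the pseudo-equatorial position, placing H5 cis to H4a and H8a (5R); both C5 epimers of 25 converge because the centre is erased in the radical. The step needs chemoselective electron transfer (ester before enone and sulfonamide), which the large gap in reduction potentials should secure. It also needs ring closure to be faster than hydrogen-atom transfer, which the activated acceptor, the three-carbon tether and high dilution should secure. The weakly acidic proton source keeps the medium from turning basic and so protects the α-sulfonamido ketone.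

Step 16
Reactants: 26 (2R,4aR,5R,8aS)-5-{(5R)-5-[(tert-butyldimethylsilyl)oxy]octyl}-2-methyl-1-(4-methylbenzenesulfonyl)octahydroquinolin-3(2H)-one
Product: 27 (2R,3R,4aR,5R,8aS)-5-{(5R)-5-[(tert-butyldimethylsilyl)oxy]octyl}-2-methyl-1-(4-methylbenzenesulfonyl)decahydroquinolin-3-ol
Conditions: LiBH(s-Bu)3, THF, −78 °C; H2O
Reagents that add atoms: none
Why: The bulky hydride should approach C3 on the convex face, anti to the axial C2 methyl group and away from the carbocycle, giving the equatorial 3R alcohol (2,3-cis). This fixes C3 in a defined but provisional configuration that step 18 inverts. The low temperature avoids enolisation toward C2.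

Step 17
Reactants: 27 (2R,3R,4aR,5R,8aS)-5-{(5R)-5-[(tert-butyldimethylsilyl)oxy]octyl}-2-methyl-1-(4-methylbenzenesulfonyl)decahydroquinolin-3-ol
Product: 29 tert-butyl (2R,3R,4aR,5R,8aS)-5-{(5R)-5-[(tert-butyldimethylsilyl)oxy]octyl}-3-hydroxy-2-methyloctahydroquinoline-1(2H)-carboxylate, via free amino alcohol 28 (not isolated)
Conditions: Na[C10H8] (sodium naphthalenide), DME, −78 °C; MeOH, aq. work-up; crude, Boc2O, Et3N, CH2Cl2, rt → 40 °C
Reagents that add atoms: di-tert-butyl dicarbonate, CC(C)(C)OC(=O)OC(=O)OC(C)(C)C
Why: Single-electron transfer from the arene radical anion cleaves the S–N bond; it is done here because nothing else in 27 is reducible, whereas the later enoate would be. The liberated amine is acylated on nitrogen in preference to the hindered hydroxyl group, giving a carbamate that acid removes at the end.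

Step 18
Reactants: 29 tert-butyl (2R,3R,4aR,5R,8aS)-5-{(5R)-5-[(tert-butyldimethylsilyl)oxy]octyl}-3-hydroxy-2-methyloctahydroquinoline-1(2H)-carboxylate; 30 (2E)-oct-2-enoic acid
Product: 31 tert-butyl (2R,3S,4aR,5R,8aS)-5-{(5R)-5-[(tert-butyldimethylsilyl)oxy]octyl}-2-methyl-3-{[(2E)-oct-2-enoyl]oxy}octahydroquinoline-1(2H)-carboxylate
Conditions: PPh3, DIAD, toluene, 0 °C → rt
Reagents that add atoms: none
Why: Mitsunobu esterification: the carboxylate displaces the alkoxyphosphonium group by SN2 with inversion, which sets 3S and attaches the acyl group in one step. The equatorial leaving group has no anti-periplanar hydrogen, so E2 elimination is disfavoured. Participation of the carbamate carbonyl would need a bridged, twisted intermediate and is not expected.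

Step 19
Reactants: 31 tert-butyl (2R,3S,4aR,5R,8aS)-5-{(5R)-5-[(tert-butyldimethylsilyl)oxy]octyl}-2-methyl-3-{[(2E)-oct-2-enoyl]oxy}octahydroquinoline-1(2H)-carboxylate
Product: 32 (2R,3S,4aR,5R,8aS)-5-[(5R)-5-hydroxyoctyl]-2-methyldecahydroquinolin-3-yl (2E)-oct-2-enoate (target)
Conditions: CF3CO2H/CH2Cl2/H2O (ca. 10:10:1), 0 °C → rt; cold aq. NaHCO3
Reagents that add atoms: none
Why: Acidolysis removes the tert-butyl carbamate (tert-butyl cation loss, then decarboxylation) and hydrolyses the silyl ether. The amine stays protonated until the brief cold work-up, which suppresses O→N acyl shift, and the conjugated ester is stable to acid at this temperature.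

## Compound list

1 | 2-acetylfuran [1-(furan-2-yl)ethan-1-one] | CC(=O)c1ccco1 | starting material
2 | (R)-2-methylpropane-2-sulfinamide | CC(C)(C)[S@](N)=O | starting material
3 | (R)-N-[(1E)-1-(furan-2-yl)ethylidene]-2-methylpropane-2-sulfinamide | CC(C)(C)[S@](/N=C(\C)c1ccco1)=O | intermediate (not isolated)
4 | (R)-N-[(1R)-1-(furan-2-yl)ethyl]-2-methylpropane-2-sulfinamide | CC(C)(C)[S@](N[C@H](C)c1ccco1)=O | intermediate
5 | (1R)-1-(furan-2-yl)ethan-1-aminium chloride | C[C@@H]([NH3+])c1ccco1.[Cl-] | intermediate (not isolated)
6 | N-[(1R)-1-(furan-2-yl)ethyl]-4-methylbenzenesulfonamide | Cc1ccc(cc1)S(=O)(=O)N[C@H](C)c1ccco1 | intermediate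
7 | (2R)-6-hydroxy-2-methyl-1-(4-methylbenzenesulfonyl)-1,6-dihydro-2H-pyridin-3-one (C6 epimers) | O=C1C=CC(O)N(S(=O)(=O)c2ccc(C)cc2)[C@@H]1C | intermediate
8 | allyltrimethylsilane | C=CC[Si](C)(C)C | starting material
9 | (2R,6S)-2-methyl-1-(4-methylbenzenesulfonyl)-6-(prop-2-en-1-yl)-1,6-dihydro-2H-pyridin-3-one | O=C1C=C[C@H](CC=C)N(S(=O)(=O)c2ccc(C)cc2)[C@@H]1C | intermediate
10 | (2R,3R,6S)-2-methyl-1-(4-methylbenzenesulfonyl)-6-(prop-2-en-1-yl)-1,2,3,6-tetrahydropyridin-3-ol | O[C@@H]1C=C[C@H](CC=C)N(S(=O)(=O)c2ccc(C)cc2)[C@@H]1C | intermediate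
11 | (2R,3R,6S)-2-methyl-1-(4-methylbenzenesulfonyl)-6-(prop-2-en-1-yl)-3-[(triethylsilyl)oxy]-1,2,3,6-tetrahydropyridine | CC[Si](CC)(CC)O[C@@H]1C=C[C@H](CC=C)N(S(=O)(=O)c2ccc(C)cc2)[C@@H]1C | intermediate
12 | 9-{3-[(2S,5R,6R)-6-methyl-1-(4-methylbenzenesulfonyl)-5-[(triethylsilyl)oxy]-1,2,5,6-tetrahydropyridin-2-yl]propyl}-9-borabicyclo[3.3.1]nonane | CC[Si](CC)(CC)O[C@@H]1C=C[C@H](CCCB2C3CCCC2CCC3)N(S(=O)(=O)c2ccc(C)cc2)[C@@H]1C | intermediate (not isolated)
13 | 3-[(2S,5R,6R)-6-methyl-1-(4-methylbenzenesulfonyl)-5-[(triethylsilyl)oxy]-1,2,5,6-tetrahydropyridin-2-yl]propan-1-ol | CC[Si](CC)(CC)O[C@@H]1C=C[C@H](CCCO)N(S(=O)(=O)c2ccc(C)cc2)[C@@H]1C | intermediate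
14 | (2R,3R,6S)-6-(3-iodopropyl)-2-methyl-1-(4-methylbenzenesulfonyl)-3-[(triethylsilyl)oxy]-1,2,3,6-tetrahydropyridine | CC[Si](CC)(CC)O[C@@H]1C=C[C@H](CCCI)N(S(=O)(=O)c2ccc(C)cc2)[C@@H]1C | intermediate
15 | 6-bromohex-1-ene | BrCCCCC=C | starting material
16 | (R)-2-propyloxirane [(R)-1,2-epoxypentane] | CCC[C@@H]1CO1 | starting material
17 | hex-5-enylmagnesium bromide | C=CCCCC[Mg]Br | intermediate (not isolated)
18 | (4R)-undec-10-en-4-ol | CCC[C@@H](O)CCCCCC=C | intermediate
19 | tert-butyldimethyl{[(4R)-undec-10-en-4-yl]oxy}silane | CCC[C@@H](O[Si](C)(C)C(C)(C)C)CCCCCC=C | intermediate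
20 | (7R)-7-[(tert-butyldimethylsilyl)oxy]decanoic acid | CCC[C@@H](O[Si](C)(C)C(C)(C)C)CCCCCC(=O)O | intermediate
21 | dilithium (7R)-7-[(tert-butyldimethylsilyl)oxy]dec-1-ene-1,1-bis(olate) | [Li+].[Li+].CCC[C@@H](O[Si](C)(C)C(C)(C)C)CCCCC=C([O-])[O-] | intermediate (not isolated)
22 | (7R)-7-[(tert-butyldimethylsilyl)oxy]-2-{3-[(2S,5R,6R)-6-methyl-1-(4-methylbenzenesulfonyl)-5-[(triethylsilyl)oxy]-1,2,5,6-tetrahydropyridin-2-yl]propyl}decanoic acid (C2 epimers) | CC[Si](CC)(CC)O[C@@H]1C=C[C@H](CCCC(C(=O)O)CCCC[C@H](O[Si](C)(C)C(C)(C)C)CCC)N(S(=O)(=O)c2ccc(C)cc2)[C@@H]1C | intermediate (not isolated)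
23 | (7R)-7-[(tert-butyldimethylsilyl)oxy]-2-{3-[(2S,5R,6R)-5-hydroxy-6-methyl-1-(4-methylbenzenesulfonyl)-1,2,5,6-tetrahydropyridin-2-yl]propyl}decanoic acid (C2 epimers) | O[C@@H]1C=C[C@H](CCCC(C(=O)O)CCCC[C@H](O[Si](C)(C)C(C)(C)C)CCC)N(S(=O)(=O)c2ccc(C)cc2)[C@@H]1C | intermediate
24 | (7R)-7-[(tert-butyldimethylsilyl)oxy]-2-{3-[(2S,6R)-6-methyl-1-(4-methylbenzenesulfonyl)-5-oxo-1,2,5,6-tetrahydropyridin-2-yl]propyl}decanoic acid (C2 epimers) | O=C1C=C[C@H](CCCC(C(=O)O)CCCC[C@H](O[Si](C)(C)C(C)(C)C)CCC)N(S(=O)(=O)c2ccc(C)cc2)[C@@H]1C | intermediate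
25 | 1,3-dioxoisoindolin-2-yl (7R)-7-[(tert-butyldimethylsilyl)oxy]-2-{3-[(2S,6R)-6-methyl-1-(4-methylbenzenesulfonyl)-5-oxo-1,2,5,6-tetrahydropyridin-2-yl]propyl}decanoate (C2 epimers) | O=C1C=C[C@H](CCCC(C(=O)ON2C(=O)c3ccccc3C2=O)CCCC[C@H](O[Si](C)(C)C(C)(C)C)CCC)N(S(=O)(=O)c2ccc(C)cc2)[C@@H]1C | intermediate
26 | (2R,4aR,5R,8aS)-5-{(5R)-5-[(tert-butyldimethylsilyl)oxy]octyl}-2-methyl-1-(4-methylbenzenesulfonyl)octahydroquinolin-3(2H)-one | O=C1C[C@@H]2[C@H](CCCC[C@H](O[Si](C)(C)C(C)(C)C)CCC)CCC[C@@H]2N(S(=O)(=O)c2ccc(C)cc2)[C@@H]1C | intermediate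
27 | (2R,3R,4aR,5R,8aS)-5-{(5R)-5-[(tert-butyldimethylsilyl)oxy]octyl}-2-methyl-1-(4-methylbenzenesulfonyl)decahydroquinolin-3-ol | O[C@@H]1C[C@@H]2[C@H](CCCC[C@H](O[Si](C)(C)C(C)(C)C)CCC)CCC[C@@H]2N(S(=O)(=O)c2ccc(C)cc2)[C@@H]1C | intermediate
28 | (2R,3R,4aR,5R,8aS)-5-{(5R)-5-[(tert-butyldimethylsilyl)oxy]octyl}-2-methyldecahydroquinolin-3-ol | O[C@@H]1C[C@@H]2[C@H](CCCC[C@H](O[Si](C)(C)C(C)(C)C)CCC)CCC[C@@H]2N[C@@H]1C | intermediate (not isolated)
29 | tert-butyl (2R,3R,4aR,5R,8aS)-5-{(5R)-5-[(tert-butyldimethylsilyl)oxy]octyl}-3-hydroxy-2-methyloctahydroquinoline-1(2H)-carboxylate | O[C@@H]1C[C@@H]2[C@H](CCCC[C@H](O[Si](C)(C)C(C)(C)C)CCC)CCC[C@@H]2N(C(=O)OC(C)(C)C)[C@@H]1C | intermediate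
30 | (2E)-oct-2-enoic acid | CCCCC/C=C/C(=O)O | starting material
31 | tert-butyl (2R,3S,4aR,5R,8aS)-5-{(5R)-5-[(tert-butyldimethylsilyl)oxy]octyl}-2-methyl-3-{[(2E)-oct-2-enoyl]oxy}octahydroquinoline-1(2H)-carboxylate | CCCCC/C=C/C(=O)O[C@H]1C[C@@H]2[C@H](CCCC[C@H](O[Si](C)(C)C(C)(C)C)CCC)CCC[C@@H]2N(C(=O)OC(C)(C)C)[C@@H]1C | intermediate
32 | (2R,3S,4aR,5R,8aS)-5-[(5R)-5-hydroxyoctyl]-2-methyldecahydroquinolin-3-yl (2E)-oct-2-enoate | CCCCC/C=C/C(=O)O[C@H]1C[C@@H]2[C@H](CCCC[C@H](O)CCC)CCC[C@@H]2N[C@@H]1C | target

## Step count and least certain steps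

Total: 19 steps. Longest linear sequence: 16 steps (steps 1–8 and 12–19, from 1). The acid 20 is made in a three-step branch (steps 9–11).

**Step 15 (key step).** The most likely failure is that the radical or the enone is diverted before ring closure. This could happen by a 1,5-hydrogen shift from the allylic, nitrogen-bearing C8a–H, by direct cathodic reduction of the enone as the ester is used up, or by base build-up that aromatises the sulfonyl dihydropyridinone with loss of sulfinate. In addition, discrimination between the two chair closures at C5 may be incomplete at ambient temperature, because the pseudo-equatorial preference of a chain on a planar radical carbon is modest. The fallback sets out from 24. Coupling with 1-hydroxypyridine-2(1H)-thione (DIC, CH2Cl2, dark) would give the O-acyl thiohydroxamate F1, which is photolysed with visible light at −30 °C in the presence of t-BuSH. This is a neutral radical chain without electrode, metal ions or accumulating anions, in which the α-keto radical is quenched by hydrogen-atom transfer from the thiol. The low temperature should also sharpen the chair preference at C5. The fallback comes back to the route at 26.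

**Step 18.** The most likely failure is slow SN2 displacement at C3, which is flanked by the axial-methyl-bearing C2. The alkoxyphosphonium ion is then consumed by acyl transfer with retention or by anhydride formation, helped by the modest acidity of the enoic acid. The fallback separates inversion from acylation and moves the inversion to the sulfonamide stage. It sets out from 27: Mitsunobu reaction with 4-nitrobenzoic acid (PPh3, DIAD) would give the inverted 4-nitrobenzoate F2, and K2CO3 in MeOH the 3S sulfonamide alcohol F3. Na[C10H8] would then give the 3S amino alcohol F4 (not isolated) and Boc2O the 3S carbamate alcohol F5. F5 is acylated with 30 under Yamaguchi conditions (2,4,6-trichlorobenzoyl chloride, Et3N, DMAP), which proceeds with retention. The fallback comes back to the route at 31.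

**Step 12.** The most likely failure is proton transfer or E2 elimination on the iodide by the strongly basic, aggregated enediolate, which would give low conversion. Erosion of the tert-butyldimethylsilyl ether during removal of the triethylsilyl group is a second concern. The fallback carries the carboxyl group through the C–C bond formation as an ester. It sets out from 20, which is converted with Me3SiCHN2 in MeOH/toluene into the methyl ester F6. The monolithium enolate of F6 (LiN(iPr)2, THF/DMPU) is alkylated with 14 to the coupled methyl ester F7, and LiOH in THF/MeOH/H2O then gives the acid. The fallback comes back to the route at 22 and continues with the methanolysis to 23.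

**Step 19.** The most likely failure is incomplete cleavage of the secondary silyl ether, or trifluoroacetylation of the liberated alcohol, followed by O→N acyl shift while the free amine is exposed during neutralisation. The fallback is a staged, orthogonal unmasking that sets out from 31. HF·pyridine in THF would remove only the silyl ether to give the hydroxy carbamate F8. Me3SiOTf/2,6-lutidine in CH2Cl2 at 0 °C, followed by MeOH, would then cleave the carbamate without aqueous acid. The fallback comes back at 32.

## Further compounds

F1 | step 15 | 2-thioxopyridin-1(2H)-yl (7R)-7-[(tert-butyldimethylsilyl)oxy]-2-{3-[(2S,6R)-6-methyl-1-(4-methylbenzenesulfonyl)-5-oxo-1,2,5,6-tetrahydropyridin-2-yl]propyl}decanoate | O=C1C=C[C@H](CCCC(C(=O)ON2C=CC=CC2=S)CCCC[C@H](O[Si](C)(C)C(C)(C)C)CCC)N(S(=O)(=O)c2ccc(C)cc2)[C@@H]1C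
F2 | step 18 | (2R,3S,4aR,5R,8aS)-5-{(5R)-5-[(tert-butyldimethylsilyl)oxy]octyl}-2-methyl-1-(4-methylbenzenesulfonyl)decahydroquinolin-3-yl 4-nitrobenzoate | [O-][N+](=O)c1ccc(cc1)C(=O)O[C@H]1C[C@@H]2[C@H](CCCC[C@H](O[Si](C)(C)C(C)(C)C)CCC)CCC[C@@H]2N(S(=O)(=O)c2ccc(C)cc2)[C@@H]1C
F3 | step 18 | (2R,3S,4aR,5R,8aS)-5-{(5R)-5-[(tert-butyldimethylsilyl)oxy]octyl}-2-methyl-1-(4-methylbenzenesulfonyl)decahydroquinolin-3-ol | O[C@H]1C[C@@H]2[C@H](CCCC[C@H](O[Si](C)(C)C(C)(C)C)CCC)CCC[C@@H]2N(S(=O)(=O)c2ccc(C)cc2)[C@@H]1C
F4 | step 18 | (2R,3S,4aR,5R,8aS)-5-{(5R)-5-[(tert-butyldimethylsilyl)oxy]octyl}-2-methyldecahydroquinolin-3-ol | O[C@H]1C[C@@H]2[C@H](CCCC[C@H](O[Si](C)(C)C(C)(C)C)CCC)CCC[C@@H]2N[C@@H]1C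
F5 | step 18 | tert-butyl (2R,3S,4aR,5R,8aS)-5-{(5R)-5-[(tert-butyldimethylsilyl)oxy]octyl}-3-hydroxy-2-methyloctahydroquinoline-1(2H)-carboxylate | O[C@H]1C[C@@H]2[C@H](CCCC[C@H](O[Si](C)(C)C(C)(C)C)CCC)CCC[C@@H]2N(C(=O)OC(C)(C)C)[C@@H]1C
F6 | step 12 | methyl (7R)-7-[(tert-butyldimethylsilyl)oxy]decanoate | CCC[C@@H](O[Si](C)(C)C(C)(C)C)CCCCCC(=O)OC
F7 | step 12 | methyl (7R)-7-[(tert-butyldimethylsilyl)oxy]-2-{3-[(2S,5R,6R)-6-methyl-1-(4-methylbenzenesulfonyl)-5-[(triethylsilyl)oxy]-1,2,5,6-tetrahydropyridin-2-yl]propyl}decanoate (C2 epimers) | CC[Si](CC)(CC)O[C@@H]1C=C[C@H](CCCC(C(=O)OC)CCCC[C@H](O[Si](C)(C)C(C)(C)C)CCC)N(S(=O)(=O)c2ccc(C)cc2)[C@@H]1C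
F8 | step 19 | tert-butyl (2R,3S,4aR,5R,8aS)-5-[(5R)-5-hydroxyoctyl]-2-methyl-3-{[(2E)-oct-2-enoyl]oxy}octahydroquinoline-1(2H)-carboxylate | CCCCC/C=C/C(=O)O[C@H]1C[C@@H]2[C@H](CCCC[C@H](O)CCC)CCC[C@@H]2N(C(=O)OC(C)(C)C)[C@@H]1C
A1 | alternative 1 | methyl (3S)-3-{(tert-butoxycarbonyl)[(2R)-3-oxobutan-2-yl]amino}cyclohex-1-ene-1-carboxylate | COC(=O)C1=C[C@@H](N(C(=O)OC(C)(C)C)[C@H](C)C(C)=O)CCC1
A2 | alternative 1 | methyl (2R,4aR,5R,8aS)-1-(tert-butoxycarbonyl)-2-methyl-3-oxodecahydroquinoline-5-carboxylate | O=C1C[C@@H]2[C@H](C(=O)OC)CCC[C@@H]2N(C(=O)OC(C)(C)C)[C@@H]1C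
A3 | alternative 2 | (2R,3S,6R,11R)-N-benzyl-3-(benzyloxy)-11-[(tert-butyldiphenylsilyl)oxy]-5-(dimethoxymethyl)-6-[(2Z)-3-(trimethylsilyl)prop-2-en-1-yl]tetradecan-2-amine (C5 epimers) | COC(OC)C(C[C@H](OCc1ccccc1)[C@@H](C)NCc1ccccc1)[C@H](CCCC[C@H](O[Si](c1ccccc1)(c1ccccc1)C(C)(C)C)CCC)C/C=C\[Si](C)(C)C
A4 | alternative 2 | (2R,3S,4aR,5R,8aS)-1-benzyl-3-(benzyloxy)-5-{(5R)-5-[(tert-butyldiphenylsilyl)oxy]octyl}-2-methyl-1,2,3,4,4a,5,6,8a-octahydroquinoline | C(c1ccccc1)O[C@H]1C[C@@H]2[C@H](CCCC[C@H](O[Si](c3ccccc3)(c3ccccc3)C(C)(C)C)CCC)CC=C[C@@H]2N(Cc2ccccc2)[C@@H]1C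
A5 | alternative 3 | (1S)-1-[(2R,3aR,4R,7aS)-4-{(5R)-5-[(tert-butyldimethylsilyl)oxy]octyl}-1-(prop-2-en-1-yl)octahydro-1H-indol-2-yl]ethan-1-ol | C=CCN1[C@@H]([C@H](C)O)C[C@@H]2[C@H](CCCC[C@H](O[Si](C)(C)C(C)(C)C)CCC)CCC[C@H]12
A6 | alternative 3 | (2R,3S,4aR,5R,8aS)-5-{(5R)-5-[(tert-butyldimethylsilyl)oxy]octyl}-2-methyl-1-(prop-2-en-1-yl)decahydroquinolin-3-yl trifluoroacetate | FC(F)(F)C(=O)O[C@H]1C[C@@H]2[C@H](CCCC[C@H](O[Si](C)(C)C(C)(C)C)CCC)CCC[C@@H]2N(CC=C)[C@@H]1C
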